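**Retrosynthetic overview**

- The route rests on two adjacent carbons of the benzene ring: C3, which carries C1' of the heptadecyl chain, and C4, which carries oxygen and sits next to the methoxy-bearing C5. This is the pattern left when a carbon nucleophile and an electrophile add across a 3-methoxybenzyne.
- Endgame: cleave the C1 O–Si bond last; before that, form the C4 O–CH3 bond by methylating the hindered phenol 10.
- Key disconnection: the C3–C1' and C4–O bonds of 10 lead back to the C3–C4 aryne from fluoroarene 2, heptadecylmagnesium bromide 4, B(OMe)3 and H2O2.
- Fluoroarene 2 comes from 3-fluoro-5-methoxyphenol 1 by silylation; Grignard 4 comes from 1-bromoheptadecane 3 and Mg.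
- No ring is formed at any stage; the single benzene ring is bought with 1.

Key step: step 3

Remark: ring positions are numbered as in the target throughout (C1 carries the free OH, C3 the heptadecyl chain, C4 and C5 the methoxy groups; C1' is the first chain carbon).

**Step 1**
Reactants: 1 3-fluoro-5-methoxyphenol
Product: 2 (3-fluoro-5-methoxyphenoxy)triisopropylsilane
Conditions: iPr3SiCl (1.2 equiv), imidazole (2.5 equiv), DMF, rt
Reagents that add atoms: triisopropylsilyl chloride, CC(C)[Si](Cl)(C(C)C)C(C)C
Why: Standard O-silylation of a phenol through the N-silylimidazolium species; the triisopropylsilyl ether is chosen because it withstands organolithium and Grignard reagents and shields both of its ortho C-H bonds from later lithiation.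

**Step 2**
Reactants: 3 1-bromoheptadecane
Product: 4 heptadecylmagnesium bromide
Conditions: Mg turnings (1.5 equiv), I2 (crystal), THF, 45-50 °C, slow addition of 3; titrated before use
Reagents that add atoms: magnesium, [Mg]
Why: Grignard formation by insertion of magnesium into a primary C-Br bond, with every atom of 3 retained; slow addition at moderate dilution keeps Wurtz coupling low.

**Step 3**
Reactants: 2 (3-fluoro-5-methoxyphenoxy)triisopropylsilane, 4 heptadecylmagnesium bromide, 5 trimethyl borate
Product: 10 2-heptadecyl-6-methoxy-4-(triisopropylsilyloxy)phenol, via aryllithium 6 (not isolated), via aryne 7 (not isolated), via arylmagnesium bromide 8 (not isolated), via dimethyl arylboronate 9 (not isolated)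
Conditions: sec-BuLi (1.0 equiv), THF, −78 °C, 1 h; 4 (3 equiv, THF), −78 °C → rt; 5 (5 equiv), −78 °C → rt; AcOH, 30% aq H2O2, 0 °C → rt; aq Na2SO3
Reagents that add atoms: hydrogen peroxide, OO
Why: sec-BuLi removes the C4 proton of 2, the most acidic one because it lies between F and OMe, while both C-H bonds next to the bulky, poorly coordinating OSi(iPr)3 group are shielded, and aryllithium 6 loses LiF on warming to give the C3-C4 aryne 7. Grignard 4, already present in excess when the aryne is released, adds its alkyl carbon to C3 and places magnesium on C4, because the distorted 3-alkoxyaryne is more electrophilic at the carbon remote from OMe and the C5-O bond inductively stabilises the negative charge building up at C4. The resulting ortho-methoxy arylmagnesium 8 is borylated by B(OMe)3 to 9, and H2O2 under AcOH buffering then causes the 1,2-shift of the aryl group from boron to oxygen and gives phenol 10 with the silyl ether untouched. The closest known reaction type is the vicinal carbomagnesiation and electrophile trapping of 3-alkoxybenzynes generated from ortho-lithiated fluoroarenes, joined here to the standard borylation-oxidation of an arylmagnesium halide. No ring is closed and no stereocentre is formed. Two regioselectivities are needed, the site of lithiation and the direction of addition to the aryne, and the substrate secures the first by the F/OMe flank against the shielded silyloxy flank and the second by the methoxy group on C5.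

**Step 4**
Reactants: 10 2-heptadecyl-6-methoxy-4-(triisopropylsilyloxy)phenol
Product: 11 (3-heptadecyl-4,5-dimethoxyphenoxy)triisopropylsilane
Conditions: MeI (3 equiv), K2CO3 (2 equiv), dry acetone, 55 °C
Reagents that add atoms: iodomethane, CI
Why: Williamson ether synthesis; the phenoxide of 10, although flanked by OMe and the alkyl chain, is alkylated by the small electrophile MeI, and the aryl triisopropylsilyl ether tolerates anhydrous K2CO3 in acetone.

**Step 5**
Reactants: 11 (3-heptadecyl-4,5-dimethoxyphenoxy)triisopropylsilane
Product: 12 3-heptadecyl-4,5-dimethoxyphenol
Conditions: Bu4NF (1.2 equiv), AcOH (1.2 equiv), THF, 0 °C → rt, argon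
Reagents that add atoms: none
Why: Fluoride-induced desilylation of an aryl silyl ether, driven by the strong Si-F bond; AcOH protonates the phenoxide as it forms, so the electron-rich phenol is not exposed to base and air, and the methyl ethers and the alkyl chain are inert.

**Compound list**

1 | 3-fluoro-5-methoxyphenol | COc1cc(O)cc(F)c1 | starting material
2 | (3-fluoro-5-methoxyphenoxy)triisopropylsilane | COc1cc(F)cc(O[Si](C(C)C)(C(C)C)C(C)C)c1 | intermediate
3 | 1-bromoheptadecane | CCCCCCCCCCCCCCCCCBr | starting material
4 | heptadecylmagnesium bromide | CCCCCCCCCCCCCCCCC[Mg]Br | intermediate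
5 | trimethyl borate | COB(OC)OC | starting material
6 | [2-fluoro-6-methoxy-4-(triisopropylsilyloxy)phenyl]lithium (aryllithium) | COc1cc(O[Si](C(C)C)(C(C)C)C(C)C)cc(F)c1[Li] | intermediate
7 | 3-methoxy-5-(triisopropylsilyloxy)benzyne (aryne) | COC1=CC(O[Si](C(C)C)(C(C)C)C(C)C)=CC#C1 | intermediate
8 | [2-heptadecyl-6-methoxy-4-(triisopropylsilyloxy)phenyl]magnesium bromide (arylmagnesium bromide) | CCCCCCCCCCCCCCCCCc1cc(O[Si](C(C)C)(C(C)C)C(C)C)cc(OC)c1[Mg]Br | intermediate
9 | dimethyl [2-heptadecyl-6-methoxy-4-(triisopropylsilyloxy)phenyl]boronate (dimethyl arylboronate) | CCCCCCCCCCCCCCCCCc1cc(O[Si](C(C)C)(C(C)C)C(C)C)cc(OC)c1B(OC)OC | intermediate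
10 | 2-heptadecyl-6-methoxy-4-(triisopropylsilyloxy)phenol | CCCCCCCCCCCCCCCCCc1cc(O[Si](C(C)C)(C(C)C)C(C)C)cc(OC)c1O | intermediate
11 | (3-heptadecyl-4,5-dimethoxyphenoxy)triisopropylsilane | CCCCCCCCCCCCCCCCCc1cc(O[Si](C(C)C)(C(C)C)C(C)C)cc(OC)c1OC | intermediate
12 | 3-heptadecyl-4,5-dimethoxyphenol | CCCCCCCCCCCCCCCCCc1cc(O)cc(OC)c1OC | target

**Step count**

Total steps: 5. Longest linear sequence: 4 steps (1 → 2 → 10 → 11 → 12; the branch 3 → 4 → 10 → 11 → 12 is equally long).

**Steps most likely to fail**

Step 3 (key step). Several things may go wrong:
- lithiation may occur in part next to the silyloxy group;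
- the aryl metal species 6 or 8 may add to the aryne in competition with 4 and give biaryls;
- the long-chain Grignard may come out of solution at −78 °C, so that the aryne is released without enough nucleophile;
- borylation of the di-ortho-substituted arylmagnesium may be incomplete, so that protonation takes the place of oxygenation;
- surplus 4 is borylated and oxidised as well, and its alcohol has to be removed by chromatography.

Fallback: the route sets out from 3 and comes back at 12. Commercial 1,2-dimethoxybenzene is lithiated at the position next to a methoxy group with n-BuLi and TMEDA in THF at 0 °C to give (2,3-dimethoxyphenyl)lithium F1. F1 is alkylated with 3 to give 1-heptadecyl-2,3-dimethoxybenzene F2. C-H borylation of F2 with B2pin2, catalysed by [Ir(OMe)(cod)]2 and 4,4'-di-tert-butyl-2,2'-bipyridine in hexane at 80 °C, is steered by sterics to the only C-H bond without an ortho substituent. It should give 2-(3-heptadecyl-4,5-dimethoxyphenyl)-4,4,5,5-tetramethyl-1,3,2-dioxaborolane F3. Oxidation of F3 with H2O2 and NaOH in THF-water at 0 °C gives 12 directly, so that 10 and 11 are bypassed.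

Step 4. The di-ortho-substituted phenoxide may be alkylated slowly, and under prolonged basic heating the aryl silyl ether may be lost, after which both oxygens would be methylated. Fallback: the route sets out from 10 and comes back at 11. A Mitsunobu etherification with MeOH, PPh3 and diisopropyl azodicarboxylate in THF at 0 °C → rt methylates the phenol under neutral conditions through the methoxyphosphonium ion. No base is present, so the silyl ether is not at risk. This fallback makes no compound outside the compound list.

Step 2. Initiation of the waxy long-chain bromide may be sluggish, and Wurtz coupling may lower the titre of the reagent on which the key step depends. Fallback: the route sets out from 3 and comes back at 4. A Finkelstein exchange with NaI in acetone gives 1-iodoheptadecane F4. Iodine-lithium exchange with t-BuLi (2.1 equiv) in Et2O-pentane at −78 °C gives heptadecyllithium F5. Transmetalation with MgBr2·OEt2 at −78 °C → 0 °C gives 4 without any contact between the alkyl halide and magnesium metal.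

**Further compounds**

F1 | step 3 | (2,3-dimethoxyphenyl)lithium | [Li]c1cccc(OC)c1OC
F2 | step 3 | 1-heptadecyl-2,3-dimethoxybenzene | CCCCCCCCCCCCCCCCCc1cccc(OC)c1OC
F3 | step 3 | 2-(3-heptadecyl-4,5-dimethoxyphenyl)-4,4,5,5-tetramethyl-1,3,2-dioxaborolane | CCCCCCCCCCCCCCCCCc1cc(B2OC(C)(C)C(C)(C)O2)cc(OC)c1OC
F0 | step 4 | none | none
F4 | step 2 | 1-iodoheptadecane | CCCCCCCCCCCCCCCCCI
F5 | step 2 | heptadecyllithium | [Li]CCCCCCCCCCCCCCCCC
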